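**Retrosynthetic overview**

1. The side chain is numbered C1' (the CH2 on the ring) to C32'. The last step unmasks the quinone by tetravalent-cerium oxidation of a hydroquinone dimethyl ether; before it, a C20 aryl (E)-alkenyl iodide and a C31 hexaene are joined at C7'–C8' by one-pot 9-BBN hydroboration/B-alkyl Suzuki–Miyaura coupling.
2. Enabling feature: C7' is the methyl-bearing sp2 carbon of the (E)-C6'=C7' alkene, so it can carry iodine with fixed geometry. C8'H2–C9'H2 lies directly beside the C10'=C11' alkene, so it maps back onto the vinyl end of a C8'=C9'–C10'=C11' diene, the only monosubstituted C=C among seven and the only one 9-BBN attacks.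
3. Iodide half: menadione → dimethyl ether → benzylic chloride; zirconium-catalysed carboalumination/nickel-catalysed benzylation sets (E)-C2'=C3'; propynylation and hydrozirconation–iodination set (E)-C6'=C7'–I.
4. Tail half: all-E geranylgeraniol supplies the four alkenes C10'=C11' to C22'=C23' and (S)-citronellyl bromide the C27' stereocenter; SeO2 ω-hydroxylation, bromination and copper-catalysed sp3–sp3 coupling (C24'–C25') join them, then enal formation and methylenation give the diene.
5. Rings: no ring is formed in the route; the benzo ring and the masked quinone ring both come intact from menadione, and the quinone ring is unmasked last.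

Key step: step 15

Remark on the chemistry: all-E geranylgeraniol and (S)-citronellyl bromide are taken as purchased in high geometric and enantiomeric purity, so the route creates no stereocenter.

**Route**

Step 1
Reactants: 1 menadione (2-methylnaphthalene-1,4-dione)
Product: 3 1,4-dimethoxy-2-methylnaphthalene, via menadiol 2 (not isolated)
Conditions: Na2S2O4, Bu4NBr (cat.), THF/H2O, rt; then aq. KOH, Me2SO4, rt
Reagents that add atoms: dimethyl sulfate, COS(=O)(=O)OC
Why: Dithionite reduces the quinone to menadiol, which is O-methylated twice in the same flask under phase-transfer Williamson conditions (reductive methylation), so that the quinone is masked as an arene inert to the organometallic steps.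

Step 2
Reactants: 3 1,4-dimethoxy-2-methylnaphthalene
Product: 4 2-(chloromethyl)-1,4-dimethoxy-3-methylnaphthalene
Conditions: (CH2O)n, 37% aq. HCl, HCl gas, 1,4-dioxane, rt to 40 °C
Reagents that add atoms: formaldehyde (as paraformaldehyde), C=O; hydrogen chloride, Cl
Why: Blanc chloromethylation, an electrophilic aromatic substitution that can only occur at C3, the single free position of the electron-rich dimethoxy ring.

Step 3
Reactants: 5 tert-butyl(but-3-yn-1-yloxy)dimethylsilane; 4 2-(chloromethyl)-1,4-dimethoxy-3-methylnaphthalene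
Product: 7 tert-butyl{[(3E)-5-(1,4-dimethoxy-3-methylnaphthalen-2-yl)-3-methylpent-3-en-1-yl]oxy}dimethylsilane, via alkenylalane 6 (not isolated)
Conditions: 5 (1.3 equiv), Me3Al (2.5 equiv), Cp2ZrCl2 (0.25 equiv), ClCH2CH2Cl, rt; volatiles removed, THF; then 4, Ni(PPh3)2Cl2 (3 mol %) reduced beforehand with n-BuLi (6 mol %) to zerovalent nickel, 0 °C to rt
Reagents that add atoms: trimethylaluminium, C[Al](C)C
Why: Negishi zirconium-catalysed carboalumination adds CH3 and Al syn across the terminal alkyne (CH3 to the internal carbon), and the zerovalent-nickel-catalysed alkenylalane–benzyl chloride cross-coupling proceeds with retention, which fixes the (E)-C2'=C3' alkene.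

Step 4
Reactants: 7 tert-butyl{[(3E)-5-(1,4-dimethoxy-3-methylnaphthalen-2-yl)-3-methylpent-3-en-1-yl]oxy}dimethylsilane
Product: 8 (3E)-5-(1,4-dimethoxy-3-methylnaphthalen-2-yl)-3-methylpent-3-en-1-ol
Conditions: Bu4NF, THF, 0 °C to rt
Reagents that add atoms: none
Why: Fluoride-driven cleavage of the Si–O bond (silyl ether deprotection) frees the primary alcohol without touching the aryl methyl ethers or the alkene.

Step 5
Reactants: 8 (3E)-5-(1,4-dimethoxy-3-methylnaphthalen-2-yl)-3-methylpent-3-en-1-ol
Product: 9 2-[(2E)-5-iodo-3-methylpent-2-en-1-yl]-1,4-dimethoxy-3-methylnaphthalene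
Conditions: I2, PPh3, imidazole, CH2Cl2, 0 °C to rt
Reagents that add atoms: iodine, [I][I]
Why: Appel-type iodination, in which iodide displaces the alkoxyphosphonium leaving group by SN2 at the primary carbon.

Step 6
Reactants: 9 2-[(2E)-5-iodo-3-methylpent-2-en-1-yl]-1,4-dimethoxy-3-methylnaphthalene; 10 1-propynyllithium
Product: 11 1,4-dimethoxy-2-methyl-3-[(2E)-3-methyloct-2-en-6-yn-1-yl]naphthalene
Conditions: THF/DMPU, −20 °C to rt
Reagents that add atoms: none
Why: SN2 alkylation of a lithium acetylide by a primary iodide, favoured over E2 by the dipolar cosolvent, brings in C6', C7' and the C7' methyl group as a 2-alkyne.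

Step 7
Reactants: 11 1,4-dimethoxy-2-methyl-3-[(2E)-3-methyloct-2-en-6-yn-1-yl]naphthalene
Product: 13 2-[(2E,6E)-7-iodo-3-methylocta-2,6-dien-1-yl]-1,4-dimethoxy-3-methylnaphthalene, via alkenylzirconocene 12 (not isolated)
Conditions: Cp2Zr(H)Cl (1.5 equiv), THF, rt to 50 °C; then I2, THF, −20 °C
Reagents that add atoms: iodine, [I][I]
Why: Hydrozirconation with Cp2Zr(H)Cl is a syn addition, and the excess hydride equilibrates the regioisomers towards zirconium on the less hindered methyl-bearing C7', so that iodinolysis with retention should give the (6E)-iodoalkene.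

Step 8
Reactants: 14 geranylgeraniol, (2E,6E,10E)-3,7,11,15-tetramethylhexadeca-2,6,10,14-tetraen-1-ol
Product: 15 tert-butyldimethyl{[(2E,6E,10E)-3,7,11,15-tetramethylhexadeca-2,6,10,14-tetraen-1-yl]oxy}silane
Conditions: TBSCl, imidazole, DMF, rt
Reagents that add atoms: tert-butyldimethylsilyl chloride, CC(C)(C)[Si](C)(C)Cl
Why: Standard imidazole-mediated silylation of the primary allylic alcohol protects it against the oxidation and the Grignard coupling that follow.

Step 9
Reactants: 15 tert-butyldimethyl{[(2E,6E,10E)-3,7,11,15-tetramethylhexadeca-2,6,10,14-tetraen-1-yl]oxy}silane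
Product: 16 (2E,6E,10E,14E)-16-[(tert-butyldimethylsilyl)oxy]-2,6,10,14-tetramethylhexadeca-2,6,10,14-tetraen-1-ol
Conditions: SeO2 (0.3 equiv), t-BuOOH (3 equiv), salicylic acid (0.1 equiv), CH2Cl2, 0 °C to rt, stopped at partial conversion
Reagents that add atoms: tert-butyl hydroperoxide, CC(C)(C)OO (terminal oxidant; its oxygen reaches the substrate through SeO2)
Why: Sharpless catalytic SeO2 allylic oxidation (ene reaction, then [2,3]-sigmatropic shift) should hydroxylate the (E)-methyl group of the terminal isopropylidene, the most accessible and electron-rich alkene, while the alkene next to the silyloxy group is deactivated.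

Step 10
Reactants: 16 (2E,6E,10E,14E)-16-[(tert-butyldimethylsilyl)oxy]-2,6,10,14-tetramethylhexadeca-2,6,10,14-tetraen-1-ol
Product: 17 {[(2E,6E,10E,14E)-16-bromo-3,7,11,15-tetramethylhexadeca-2,6,10,14-tetraen-1-yl]oxy}(tert-butyl)dimethylsilane
Conditions: CBr4, PPh3, CH2Cl2, −20 to 0 °C
Reagents that add atoms: carbon tetrabromide, BrC(Br)(Br)Br
Why: Appel bromination of the primary allylic alcohol, SN2 attack of bromide on the alkoxyphosphonium ion at low temperature, keeps the (E) geometry and avoids allylic transposition.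

Step 11
Reactants: 17 {[(2E,6E,10E,14E)-16-bromo-3,7,11,15-tetramethylhexadeca-2,6,10,14-tetraen-1-yl]oxy}(tert-butyl)dimethylsilane; 18 (S)-citronellyl bromide, (6S)-8-bromo-2,6-dimethyloct-2-ene
Product: 20 tert-butyl{[(2E,6E,10E,14E,19R)-3,7,11,15,19,23-hexamethyltetracosa-2,6,10,14,22-pentaen-1-yl]oxy}dimethylsilane, via Grignard reagent 19 (not isolated)
Conditions: 18, Mg, THF, rt to 40 °C; then 17, Li2CuCl4 (5 mol %), THF, −40 to 0 °C
Reagents that add atoms: none
Why: Copper-catalysed Kochi-type coupling of a primary alkyl Grignard reagent with a primary allylic bromide, which with Li2CuCl4 in THF should go by direct SN2 displacement with retained (E) geometry; the C27' stereocenter comes unchanged from (S)-citronellyl bromide, its descriptor becoming R only through the change in CIP priorities.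

Step 12
Reactants: 20 tert-butyl{[(2E,6E,10E,14E,19R)-3,7,11,15,19,23-hexamethyltetracosa-2,6,10,14,22-pentaen-1-yl]oxy}dimethylsilane
Product: 21 (2E,6E,10E,14E,19R)-3,7,11,15,19,23-hexamethyltetracosa-2,6,10,14,22-pentaen-1-ol
Conditions: Bu4NF, THF, rt
Reagents that add atoms: none
Why: Fluoride-driven silyl ether cleavage returns the primary allylic alcohol.

Step 13
Reactants: 21 (2E,6E,10E,14E,19R)-3,7,11,15,19,23-hexamethyltetracosa-2,6,10,14,22-pentaen-1-ol
Product: 22 (2E,6E,10E,14E,19R)-3,7,11,15,19,23-hexamethyltetracosa-2,6,10,14,22-pentaenal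
Conditions: MnO2 (activated, excess), CH2Cl2, rt
Reagents that add atoms: none
Why: MnO2 oxidises only the allylic alcohol, under neutral conditions that leave the (2E) geometry and the remote stereocenter intact.

Step 14
Reactants: 22 (2E,6E,10E,14E,19R)-3,7,11,15,19,23-hexamethyltetracosa-2,6,10,14,22-pentaenal
Product: 23 (3E,7E,11E,15E,20R)-4,8,12,16,20,24-hexamethylpentacosa-1,3,7,11,15,23-hexaene
Conditions: Ph3PCH3Br, KOtBu, THF, 0 °C; then 22, −78 to 0 °C
Reagents that add atoms: methyltriphenylphosphonium bromide, C[P+](c1ccccc1)(c1ccccc1)c1ccccc1.[Br-]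
Why: Wittig methylenation of the enal with the unstabilised ylide Ph3P=CH2 gives the terminal 1,3-diene, and no new stereo element is created.

Step 15
Reactants: 23 (3E,7E,11E,15E,20R)-4,8,12,16,20,24-hexamethylpentacosa-1,3,7,11,15,23-hexaene; 13 2-[(2E,6E)-7-iodo-3-methylocta-2,6-dien-1-yl]-1,4-dimethoxy-3-methylnaphthalene
Product: 25 2-[(2E,6E,10E,14E,18E,22E,27R)-3,7,11,15,19,23,27,31-octamethyldotriaconta-2,6,10,14,18,22,30-heptaen-1-yl]-1,4-dimethoxy-3-methylnaphthalene, via alkylborane 24 (not isolated)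
Conditions: 23 (1.3 equiv), 9-BBN (1.35 equiv), THF, 0 °C to rt; then H2O; then 13 (1.0 equiv), Pd(dppf)Cl2 (5 mol %), Ph3As (10 mol %), Cs2CO3 (3 equiv), DMF/THF/H2O, rt, degassed
Reagents that add atoms: none
Why: 9-BBN adds syn and anti-Markovnikov to the terminal vinyl group of 23 (boron on C8') to give the primary homoallylic borane 24; after base forms the hydroxyborate, zerovalent palladium (formed from Pd(dppf)Cl2) inserts into the C7'–I bond of 13 with retention, the primary alkyl group passes from boron to palladium, and reductive elimination forges the C7'–C8' bond. The closest known reaction type is the B-alkyl Suzuki–Miyaura coupling of 9-alkyl-9-BBN reagents with (E)-2-iodoalk-2-enes under Pd(dppf)Cl2/Ph3As/Cs2CO3 in aqueous DMF. No ring is closed and no stereocenter is created: the C27' center is remote and untouched, and the (E)-C6'=C7' geometry is passed on from the alkenyl iodide by stereoretentive oxidative addition and reductive elimination. The step needs hydroboration of one C=C out of six in 23, which is secured because the other five are trisubstituted and react with 9-BBN far more slowly than the monosubstituted vinyl group, and it needs boron on the terminal carbon, which the bulk of 9-BBN ensures. It also needs cross-coupling to outrun β-hydride elimination of the alkylpalladium intermediate, which the wide-bite-angle dppf ligand and the Ph3As additive should secure. In one operation the C20 and C31 halves become the complete C51 skeleton with all six (E)-alkenes, the isopropylidene end and the stereocenter in place.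

Step 16
Reactants: 25 2-[(2E,6E,10E,14E,18E,22E,27R)-3,7,11,15,19,23,27,31-octamethyldotriaconta-2,6,10,14,18,22,30-heptaen-1-yl]-1,4-dimethoxy-3-methylnaphthalene
Product: 26 2-methyl-3-[(2E,6E,10E,14E,18E,22E,27R)-3,7,11,15,19,23,27,31-octamethyldotriaconta-2,6,10,14,18,22,30-heptaen-1-yl]naphthalene-1,4-dione (CNP0319612.1)
Conditions: (NH4)2Ce(NO3)6 (2.5 equiv), MeCN/CH2Cl2/H2O, 0 °C
Reagents that add atoms: water, O
Why: Oxidative demethylation by tetravalent cerium, in which two one-electron oxidations of the electron-rich dimethoxynaphthalene, attack of water on the radical cation and loss of methanol give the 1,4-quinone, should be fast at 0 °C and spare the isolated trisubstituted alkenes.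

**Compound list**

1 | menadione (2-methylnaphthalene-1,4-dione) | CC1=CC(=O)c2ccccc2C1=O | starting material
2 | menadiol (2-methylnaphthalene-1,4-diol) | Cc1cc(O)c2ccccc2c1O | intermediate
3 | 1,4-dimethoxy-2-methylnaphthalene | COc1cc(C)c(OC)c2ccccc12 | intermediate
4 | 2-(chloromethyl)-1,4-dimethoxy-3-methylnaphthalene | COc1c(CCl)c(C)c(OC)c2ccccc12 | intermediate
5 | tert-butyl(but-3-yn-1-yloxy)dimethylsilane | C#CCCO[Si](C)(C)C(C)(C)C | starting material
6 | alkenylalane, [(1E)-4-(tert-butyldimethylsilyloxy)-2-methylbut-1-en-1-yl]dimethylaluminium | C[Al](C)/C=C(\C)CCO[Si](C)(C)C(C)(C)C | intermediate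
7 | tert-butyl{[(3E)-5-(1,4-dimethoxy-3-methylnaphthalen-2-yl)-3-methylpent-3-en-1-yl]oxy}dimethylsilane | COc1c(C)c(C/C=C(\C)CCO[Si](C)(C)C(C)(C)C)c(OC)c2ccccc12 | intermediate
8 | (3E)-5-(1,4-dimethoxy-3-methylnaphthalen-2-yl)-3-methylpent-3-en-1-ol | COc1c(C)c(C/C=C(\C)CCO)c(OC)c2ccccc12 | intermediate
9 | 2-[(2E)-5-iodo-3-methylpent-2-en-1-yl]-1,4-dimethoxy-3-methylnaphthalene | COc1c(C)c(C/C=C(\C)CCI)c(OC)c2ccccc12 | intermediate
10 | 1-propynyllithium | [Li]C#CC | starting material
11 | 1,4-dimethoxy-2-methyl-3-[(2E)-3-methyloct-2-en-6-yn-1-yl]naphthalene | COc1c(C)c(C/C=C(\C)CCC#CC)c(OC)c2ccccc12 | intermediate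
12 | alkenylzirconocene, chlorobis(cyclopentadienyl)[(2E,6E)-8-(1,4-dimethoxy-3-methylnaphthalen-2-yl)-6-methylocta-2,6-dien-2-yl]zirconium | COc1c(C)c(C/C=C(\C)CC/C=C(\C)[Zr](Cl)(C3C=CC=C3)C3C=CC=C3)c(OC)c2ccccc12 | intermediate
13 | 2-[(2E,6E)-7-iodo-3-methylocta-2,6-dien-1-yl]-1,4-dimethoxy-3-methylnaphthalene | COc1c(C)c(C/C=C(\C)CC/C=C(\C)I)c(OC)c2ccccc12 | intermediate
14 | geranylgeraniol, (2E,6E,10E)-3,7,11,15-tetramethylhexadeca-2,6,10,14-tetraen-1-ol | CC(C)=CCC/C(C)=C/CC/C(C)=C/CC/C(C)=C/CO | starting material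
15 | tert-butyldimethyl{[(2E,6E,10E)-3,7,11,15-tetramethylhexadeca-2,6,10,14-tetraen-1-yl]oxy}silane | CC(C)=CCC/C(C)=C/CC/C(C)=C/CC/C(C)=C/CO[Si](C)(C)C(C)(C)C | intermediate
16 | (2E,6E,10E,14E)-16-[(tert-butyldimethylsilyl)oxy]-2,6,10,14-tetramethylhexadeca-2,6,10,14-tetraen-1-ol | OC/C(C)=C/CC/C(C)=C/CC/C(C)=C/CC/C(C)=C/CO[Si](C)(C)C(C)(C)C | intermediate
17 | {[(2E,6E,10E,14E)-16-bromo-3,7,11,15-tetramethylhexadeca-2,6,10,14-tetraen-1-yl]oxy}(tert-butyl)dimethylsilane | BrC/C(C)=C/CC/C(C)=C/CC/C(C)=C/CC/C(C)=C/CO[Si](C)(C)C(C)(C)C | intermediate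
18 | (S)-citronellyl bromide, (6S)-8-bromo-2,6-dimethyloct-2-ene | CC(C)=CCC[C@H](C)CCBr | starting material
19 | Grignard reagent, [(3S)-3,7-dimethyloct-6-en-1-yl]magnesium bromide | CC(C)=CCC[C@H](C)CC[Mg]Br | intermediate
20 | tert-butyl{[(2E,6E,10E,14E,19R)-3,7,11,15,19,23-hexamethyltetracosa-2,6,10,14,22-pentaen-1-yl]oxy}dimethylsilane | CC(C)=CCC[C@H](C)CCC/C(C)=C/CC/C(C)=C/CC/C(C)=C/CC/C(C)=C/CO[Si](C)(C)C(C)(C)C | intermediate
21 | (2E,6E,10E,14E,19R)-3,7,11,15,19,23-hexamethyltetracosa-2,6,10,14,22-pentaen-1-ol | CC(C)=CCC[C@H](C)CCC/C(C)=C/CC/C(C)=C/CC/C(C)=C/CC/C(C)=C/CO | intermediate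
22 | (2E,6E,10E,14E,19R)-3,7,11,15,19,23-hexamethyltetracosa-2,6,10,14,22-pentaenal | CC(C)=CCC[C@H](C)CCC/C(C)=C/CC/C(C)=C/CC/C(C)=C/CC/C(C)=C/C=O | intermediate
23 | (3E,7E,11E,15E,20R)-4,8,12,16,20,24-hexamethylpentacosa-1,3,7,11,15,23-hexaene | CC(C)=CCC[C@H](C)CCC/C(C)=C/CC/C(C)=C/CC/C(C)=C/CC/C(C)=C/C=C | intermediate
24 | alkylborane, 9-[(3E,7E,11E,15E,20R)-4,8,12,16,20,24-hexamethylpentacosa-3,7,11,15,23-pentaen-1-yl]-9-borabicyclo[3.3.1]nonane | CC(C)=CCC[C@H](C)CCC/C(C)=C/CC/C(C)=C/CC/C(C)=C/CC/C(C)=C/CCB1C2CCCC1CCC2 | intermediate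
25 | 2-[(2E,6E,10E,14E,18E,22E,27R)-3,7,11,15,19,23,27,31-octamethyldotriaconta-2,6,10,14,18,22,30-heptaen-1-yl]-1,4-dimethoxy-3-methylnaphthalene | CC(C)=CCC[C@H](C)CCC/C(C)=C/CC/C(C)=C/CC/C(C)=C/CC/C(C)=C/CC/C(C)=C/CC/C(C)=C/Cc1c(C)c(OC)c2ccccc2c1OC | intermediate
26 | 2-methyl-3-[(2E,6E,10E,14E,18E,22E,27R)-3,7,11,15,19,23,27,31-octamethyldotriaconta-2,6,10,14,18,22,30-heptaen-1-yl]naphthalene-1,4-dione | CC(C)=CCC[C@H](C)CCC/C(C)=C/CC/C(C)=C/CC/C(C)=C/CC/C(C)=C/CC/C(C)=C/CC/C(C)=C/CC1=C(C)C(=O)c2ccccc2C1=O | target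

**Step count and risks**

Total step count: 16.
Longest linear sequence: 9 steps (steps 8 to 16 from geranylgeraniol; the menadione branch, steps 1 to 7, 15 and 16, is equally long).

The three steps most likely to fail:

Step 9. The SeO2 ene reaction may not stay at the terminal isopropylidene: the internal trisubstituted alkenes can also be attacked, and the new alcohol can be oxidised further to the enal, so conversion has to be cut short. The fallback sets out from 15 and rebuilds the chain end instead of oxidising it. NBS in aqueous THF should give the terminal bromohydrin F1, since the end alkene is the most exposed one in the aqueous medium. K2CO3 in MeOH closes it to the terminal epoxide F2. H5IO6 in THF/Et2O cleaves the epoxide, with loss of acetone, to the trisnor aldehyde F3. Wittig reaction with Ph3P=C(CH3)CO2Et in CH2Cl2 gives the (E)-enoate F4, and i-Bu2AlH at −78 °C reduces it to the allylic alcohol, where the route is rejoined at 16.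

Step 15. Transmetalation from boron to the hindered, methyl-substituted alkenylpalladium may be slow, which opens the way to protodeiodination of 13, protodeboronation of 24 and β-hydride elimination; any hydroboration that is not fully selective is also carried straight into the coupling. The fallback sets out from 23 and replaces the borane by an isolated, purified organozinc partner. 9-BBN followed by NaOH/H2O2 gives the homoallylic alcohol F5. I2/PPh3/imidazole converts it into the homoallylic iodide F6. Zinc dust with LiCl in THF inserts to give the alkylzinc iodide F7. Negishi coupling of F7 with 13 (Pd(PPh3)4, THF, rt) forms the same C7'–C8' bond with retention and rejoins the route at 25.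

Step 11. The organocopper intermediate may attack the far end of the allyl system (allylic transposition to a branched 1,1-disubstituted alkene), the (E) geometry may erode through allylcopper species, and Wurtz homocoupling may consume the Grignard reagent. The fallback sets out from 18 and uses a sulfone-stabilised carbanion, which alkylates allylic bromides only by direct SN2. PhSO2Na in DMF converts 18 into (S)-citronellyl phenyl sulfone F8. n-BuLi in THF/DMPU at −78 °C gives the α-lithio sulfone F9. Alkylation of F9 with 17 gives the alkylated sulfone F10 as a mixture of epimers at the sulfonyl carbon. Reductive desulfonylation with sodium amalgam Na(Hg) and Na2HPO4 in MeOH/THF removes the sulfonyl group and rejoins the route at 20.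

**Further compounds**

F1 | step 9 | (6E,10E,14E)-3-bromo-16-[(tert-butyldimethylsilyl)oxy]-2,6,10,14-tetramethylhexadeca-6,10,14-trien-2-ol (racemic at C3) | CC(C)(O)C(Br)CC/C(C)=C/CC/C(C)=C/CC/C(C)=C/CO[Si](C)(C)C(C)(C)C
F2 | step 9 | tert-butyl{[(2E,6E,10E)-13-(3,3-dimethyloxiran-2-yl)-3,7,11-trimethyltrideca-2,6,10-trien-1-yl]oxy}dimethylsilane (racemic) | CC1(C)OC1CC/C(C)=C/CC/C(C)=C/CC/C(C)=C/CO[Si](C)(C)C(C)(C)C
F3 | step 9 | (4E,8E,12E)-14-[(tert-butyldimethylsilyl)oxy]-4,8,12-trimethyltetradeca-4,8,12-trienal | O=CCC/C(C)=C/CC/C(C)=C/CC/C(C)=C/CO[Si](C)(C)C(C)(C)C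
F4 | step 9 | ethyl (2E,6E,10E,14E)-16-[(tert-butyldimethylsilyl)oxy]-2,6,10,14-tetramethylhexadeca-2,6,10,14-tetraenoate | CCOC(=O)/C(C)=C/CC/C(C)=C/CC/C(C)=C/CC/C(C)=C/CO[Si](C)(C)C(C)(C)C
F5 | step 15 | (3E,7E,11E,15E,20R)-4,8,12,16,20,24-hexamethylpentacosa-3,7,11,15,23-pentaen-1-ol | CC(C)=CCC[C@H](C)CCC/C(C)=C/CC/C(C)=C/CC/C(C)=C/CC/C(C)=C/CCO
F6 | step 15 | (3E,7E,11E,15E,20R)-1-iodo-4,8,12,16,20,24-hexamethylpentacosa-3,7,11,15,23-pentaene | CC(C)=CCC[C@H](C)CCC/C(C)=C/CC/C(C)=C/CC/C(C)=C/CC/C(C)=C/CCI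
F7 | step 15 | [(3E,7E,11E,15E,20R)-4,8,12,16,20,24-hexamethylpentacosa-3,7,11,15,23-pentaen-1-yl]zinc iodide | CC(C)=CCC[C@H](C)CCC/C(C)=C/CC/C(C)=C/CC/C(C)=C/CC/C(C)=C/CC[Zn]I
F8 | step 11 | {[(3S)-3,7-dimethyloct-6-en-1-yl]sulfonyl}benzene | CC(C)=CCC[C@H](C)CCS(=O)(=O)c1ccccc1
F9 | step 11 | [(3S)-3,7-dimethyl-1-(phenylsulfonyl)oct-6-en-1-yl]lithium | CC(C)=CCC[C@H](C)CC([Li])S(=O)(=O)c1ccccc1
F10 | step 11 | tert-butyl{[(2E,6E,10E,14E,19S)-3,7,11,15,19,23-hexamethyl-17-(phenylsulfonyl)tetracosa-2,6,10,14,22-pentaen-1-yl]oxy}dimethylsilane (epimers at C17) | CC(C)=CCC[C@H](C)CC(C/C(C)=C/CC/C(C)=C/CC/C(C)=C/CC/C(C)=C/CO[Si](C)(C)C(C)(C)C)S(=O)(=O)c1ccccc1
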